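Target is the species to watch, and always against substrate, so read the two together at each sampling.

| flask | substrate | remark | time |
|---|---|---|---|
| theta | 0.13 M | run made earlier |  |
| zeta | 0.30 M | run made earlier |  |
| flask | 0.20 M |  | 1.0 h |

| run | time / min | target / % | substrate / % |
|---|---|---|---|
| theta | 4.00 | 19 | 51 |
| theta | 12.0 | 25 | 26 |
| theta | 20.0 | 21 | 15 |
| theta | 30.0 | 16 | 14 |
| theta | 50.0 | 12 | 5 |
| theta | 60.0 | 9 | 6 |
| zeta | 10.0 | 17 | 19 |
| zeta | 20.0 | 16 | 12 |
| zeta | 30.0 | 11 | 11 |
| zeta | 40.0 | 10 | 7 |
| zeta | 50.0 | 7 | 6 |
| zeta | 60.0 | 4 | 4 |

(standard deviation of a reading: 1.5 percentage points)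



- amount of target in percent of the substrate charged, at 6.0 min, 20 min, 40 min and 1.0 h

Climb the time scales from the fastest. In the theta run about half of the substrate is gone by 4.00 min. Target crests there at a reading of 25% near 12.0 min, where target over substrate reads 0.962. From 20.0 min on, the two stop moving against each other: summed over those readings, target over substrate gives 1.45 in the theta run and 1.20 in the zeta run, and a scatter of 1.5 percentage points on readings this small does not separate them. So freeze it: both runs pooled read 1.32, the frozen ratio, late target percent over late substrate percent, a quasi-steady ratio of a draining pair, read from the readings. Target is then 57.0% of the pair.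

On the slowest rung the pair drains, at 0.0219 min⁻¹ in the theta run and 0.0313 min⁻¹ in the zeta run. Their mean 0.0266 min⁻¹ gives a half-life of 26.1 min, longer than the time to the crest.

For the new flask, whose 0.20 M lies near the geometric mean of the two charges, I take the pair at 20 min as the midpoint, 32.0%. That gives target 18.2% there, 10.7% at 40 min and 6.29% at 1.0 h. At 6.0 min the ratio has not frozen, so this reckoning gives nothing there. The forecast, made to “interpolate on log concentration”, says 20%, 18.5%, 11.5% and 7%, higher than mine at 1.0 h.

    substrate ⇌ third isomer (K = 11.0, k = 0.0300 min⁻¹)
    substrate ⇌ target (K = 0.920, k = 0.0800 min⁻¹)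
    substrate ⇌ isomer of the product (K = 49.0, k = 0.0320 min⁻¹)
    2 substrate → homo dimer (k = 0.250 L mol⁻¹ min⁻¹)

The flask gives target 20.9%, 18.4%, 10.6% and 6.41%, and the forecast stands within its margin. Substrate and target relax by their own step, both ways together, with a half-life of 0.0692 h, short against 1.0 h. Check the frozen ratio in this flask at 1.00 h: substrate stands at 5.11%, 1.32 times that is 6.75%, and target stands at 6.41%.

The data come from a simulation with constants of no real substance, noise included.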